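**Retrosynthetic overview**
1. Target 34 ← global desilylation of 33; C7'–H is set by convex-face hydride reduction of aryl hemiketal 32, made from aryllithium 31 and furofuranone 13 (this closes the second tetrahydrofuran ring).
2. Furofuranone 13 ← ring expansion of cyclopropane-fused lactone 11: formaldehyde is formally inserted into the donor–acceptor C–C bond, turning the three-membered ring into the first tetrahydrofuran ring (C7–O and C8'–C9').
3. Lactone 11 ← enantioselective intramolecular cyclopropanation of (Z)-allyl diazoacetate 10 (lactone ring, C8 and C8'), built from catechol, propargyl alcohol and bromoacetyl bromide.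
4. Aryl bromide 30 (threo 8-O-4' unit) ← Evans syn glycolate aldol of imide 23 with aldehyde 26; both syringyl rings come from 4-bromo-2,6-dimethoxyphenol 19 ← resorcinol.
5. Ring order: lactone ring with cyclopropane → first tetrahydrofuran ring (ring expansion) → second tetrahydrofuran ring (aryl addition to the lactone, then reduction).

Assumption: the SMILES is read as written, i.e. a furofuran with exo guaiacyl and endo aryl groups (7R,8S,7'S,8'S) carrying a threo (7''R,8''R) syringylglycerol 8''-O-4' ether.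

**Route**

Step 1
Reactants: 1 catechol
Product: 2 2-methoxyphenol (guaiacol)
Conditions: MeI (1.0 equiv), K2CO3, acetone, reflux
Reagents that add atoms: iodomethane, CI
Why: Williamson mono-O-methylation of the symmetrical diol with one equivalent of MeI gives mainly the mono-ether, separable from catechol and the diether by base extraction and distillation.

Step 2
Reactants: 2 2-methoxyphenol
Product: 3 4-bromo-2-methoxyphenol
Conditions: NBS, MeCN, −20 °C to rt
Reagents that add atoms: N-bromosuccinimide, O=C1CCC(=O)N1Br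
Why: Electrophilic aromatic bromination goes para to the free OH, the stronger director.

Step 3
Reactants: 3 4-bromo-2-methoxyphenol
Product: 4 (4-bromo-2-methoxyphenoxy)triisopropylsilane
Conditions: TIPSCl, imidazole, DMF, rt
Reagents that add atoms: triisopropylsilyl chloride, CC(C)[Si](Cl)(C(C)C)C(C)C
Why: Silyl ether formation; the TIPS aryl ether survives DBU, organolithium and Lewis acid steps and leaves with fluoride at the end.

Step 4
Reactants: 4 (4-bromo-2-methoxyphenoxy)triisopropylsilane; 5 prop-2-yn-1-ol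
Product: 6 3-[3-methoxy-4-(triisopropylsilyloxy)phenyl]prop-2-yn-1-ol
Conditions: PdCl2(PPh3)2 (3 mol %), CuI (5 mol %), Et3N, 70 °C
Reagents that add atoms: none
Why: Sonogashira coupling of the aryl bromide with the terminal alkyne installs C7–C9.

Step 5
Reactants: 6 3-[3-methoxy-4-(triisopropylsilyloxy)phenyl]prop-2-yn-1-ol
Product: 7 (Z)-3-[3-methoxy-4-(triisopropylsilyloxy)phenyl]prop-2-en-1-ol
Conditions: H2 (1 atm), Pd/CaCO3 poisoned with Pb(OAc)2 (Lindlar catalyst), quinoline, EtOAc, rt
Reagents that add atoms: none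
Why: Lindlar semi-hydrogenation adds H2 syn and stops at the Z alkene.

Step 6
Reactants: 7 (Z)-3-[3-methoxy-4-(triisopropylsilyloxy)phenyl]prop-2-en-1-ol; 8 bromoacetyl bromide
Product: 10 (Z)-3-[3-methoxy-4-(triisopropylsilyloxy)phenyl]allyl diazoacetate, via bromoacetate 9 (not isolated)
Conditions: 8, NaHCO3, MeCN, 0 °C; then TsNHNHTs, DBU, THF, 0 °C
Reagents that add atoms: N,N'-ditosylhydrazine, Cc1ccc(cc1)S(=O)(=O)NNS(=O)(=O)c1ccc(C)cc1
Why: O-acylation, then Fukuyama diazoacetate synthesis (N-alkylation of the ditosylhydrazine and base-induced loss of two sulfinates) converts the alcohol into the diazo ester under mild conditions.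

Step 7
Reactants: 10 (Z)-3-[3-methoxy-4-(triisopropylsilyloxy)phenyl]allyl diazoacetate
Product: 11 (1R,5S,6R)-6-[3-methoxy-4-(triisopropylsilyloxy)phenyl]-3-oxabicyclo[3.1.0]hexan-2-one (aryl endo)
Conditions: Rh2(5S-MEPY)4 (1 mol %), CH2Cl2, reflux, slow addition of 10
Reagents that add atoms: none
Why: Enantioselective intramolecular cyclopropanation by a chiral dirhodium carboxamidate carbenoid is stereospecific (Z alkene gives the endo aryl) and the catalyst sets C1 and C5 (future C8' and C8); the 5S catalyst is chosen by analogy with other cis-allylic diazoacetates and its antipode would be used if the sense proved opposite.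

Step 8
Reactants: 11 (1R,5S,6R)-6-[3-methoxy-4-(triisopropylsilyloxy)phenyl]-3-oxabicyclo[3.1.0]hexan-2-one; 12 1,3,5-trioxane
Product: 13 (3aS,4R,6aS)-4-[3-methoxy-4-(triisopropylsilyloxy)phenyl]tetrahydro-1H,3H-furo[3,4-c]furan-1-one (aryl exo, cis ring fusion)
Conditions: 12 (0.4 equiv, cracked in the flask to 1.2 equiv CH2O), TMSOTf (20 mol %), 4 Å MS, CH2Cl2, −40 to 0 °C
Reagents that add atoms: none
Why: Proposed new method: ring expansion of a mono-acceptor (lactone-fused) aryl cyclopropane by formal insertion of formaldehyde, in which O-silylation of the lactone polarises the C1–C6 bond toward a p-silyloxybenzyl cation and a silyl ketene acetal, the oxygen of monomeric formaldehyde (released in the flask from trioxane by TMSOTf) attacks C6 in an SN2-like manner with inversion (endo aryl becomes exo aryl, also the thermodynamic isomer), and the tethered oxocarbenium ion is then captured by the ketene acetal carbon in a Mukaiyama-type closure that can only give the cis-fused bicycle (C8' set, C8 untouched) and releases the silyl cation; the closest known reaction type is the Lewis-acid-catalysed (3+2) annulation of 1,1-diacceptor aryl cyclopropanes with aldehydes, not yet shown for a single lactone acceptor or for formaldehyde.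

Step 9
Reactants: 14 resorcinol
Product: 15 1,3-dimethoxybenzene
Conditions: MeI (2.5 equiv), K2CO3, acetone, reflux
Reagents that add atoms: iodomethane, CI
Why: Exhaustive Williamson O-methylation.

Step 10
Reactants: 15 1,3-dimethoxybenzene
Product: 18 2,6-dimethoxyphenol, via aryllithium 16 (not isolated), via arylboronate 17 (not isolated)
Conditions: n-BuLi, THF, 0 °C to rt; B(OMe)3, −78 °C to rt; then AcOH, 30% H2O2, 0 °C to rt
Reagents that add atoms: hydrogen peroxide, OO
Why: Directed ortho-metalation between the two methoxy groups, borylation and oxidative C–B to C–O conversion place the hydroxyl at C2.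

Step 11
Reactants: 18 2,6-dimethoxyphenol
Product: 19 4-bromo-2,6-dimethoxyphenol
Conditions: NBS, CHCl3, −40 °C to rt
Reagents that add atoms: N-bromosuccinimide, O=C1CCC(=O)N1Br
Why: Electrophilic bromination para to the phenol OH; 19 serves both syringyl rings.

Step 12
Reactants: 19 4-bromo-2,6-dimethoxyphenol; 20 bromoacetic acid
Product: 21 (4-bromo-2,6-dimethoxyphenoxy)acetic acid
Conditions: NaOH, H2O, 90 °C; then HCl
Reagents that add atoms: none
Why: Williamson ether synthesis (phenoxide SN2 on bromoacetate) forms the future 8''-O-4' ether oxygen–carbon bond.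

Step 13
Reactants: 21 (4-bromo-2,6-dimethoxyphenoxy)acetic acid
Product: 23 (S)-4-benzyl-3-[(4-bromo-2,6-dimethoxyphenoxy)acetyl]oxazolidin-2-one, via mixed anhydride 22 (not isolated)
Conditions: t-BuCOCl, Et3N, THF, −20 °C; then LiCl, (S)-4-benzyl-2-oxazolidinone, rt
Reagents that add atoms: (S)-4-benzyl-2-oxazolidinone, O=C1N[C@@H](Cc2ccccc2)CO1
Why: Mixed-anhydride N-acylation attaches the Evans auxiliary.

Step 14
Reactants: 19 4-bromo-2,6-dimethoxyphenol
Product: 24 (4-bromo-2,6-dimethoxyphenoxy)(tert-butyl)dimethylsilane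
Conditions: TBSCl, imidazole, DMF, rt
Reagents that add atoms: tert-butyldimethylsilyl chloride, CC(C)(C)[Si](C)(C)Cl
Why: Silyl protection of the phenol before metalation.

Step 15
Reactants: 24 (4-bromo-2,6-dimethoxyphenoxy)(tert-butyl)dimethylsilane
Product: 26 4-(tert-butyldimethylsilyloxy)-3,5-dimethoxybenzaldehyde, via aryllithium 25 (not isolated)
Conditions: n-BuLi, THF, −78 °C; DMF, −78 to 0 °C; H2O
Reagents that add atoms: N,N-dimethylformamide, CN(C)C=O
Why: Bromine–lithium exchange and formylation with DMF (Bouveault aldehyde synthesis).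

Step 16
Reactants: 23 (S)-4-benzyl-3-[(4-bromo-2,6-dimethoxyphenoxy)acetyl]oxazolidin-2-one; 26 4-(tert-butyldimethylsilyloxy)-3,5-dimethoxybenzaldehyde
Product: 28 (S)-4-benzyl-3-[(2S,3R)-2-(4-bromo-2,6-dimethoxyphenoxy)-3-[4-(tert-butyldimethylsilyloxy)-3,5-dimethoxyphenyl]-3-hydroxypropanoyl]oxazolidin-2-one, via boron enolate 27 (not isolated)
Conditions: Bu2BOTf, i-Pr2NEt, CH2Cl2, −78 to 0 °C; 26, −78 to 0 °C; then pH 7 buffer, MeOH, H2O2
Reagents that add atoms: none
Why: Evans boron glycolate aldol: the Z enolate reacts through a Zimmerman–Traxler chair and the (S)-benzyl auxiliary directs the syn (2S,3R) adduct, i.e. the threo C7''/C8'' pair.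

Step 17
Reactants: 28 Evans aldol adduct
Product: 29 (1R,2R)-2-(4-bromo-2,6-dimethoxyphenoxy)-1-[4-(tert-butyldimethylsilyloxy)-3,5-dimethoxyphenyl]propane-1,3-diol
Conditions: LiBH4, MeOH (1 equiv), THF, 0 °C
Reagents that add atoms: none
Why: Reductive cleavage of the imide gives the primary alcohol and returns the auxiliary without touching either stereocentre.

Step 18
Reactants: 29 (1R,2R)-diol
Product: 30 (1R,2R)-2-(4-bromo-2,6-dimethoxyphenoxy)-1,3-bis(tert-butyldimethylsilyloxy)-1-[4-(tert-butyldimethylsilyloxy)-3,5-dimethoxyphenyl]propane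
Conditions: TBSOTf (2.5 equiv), 2,6-lutidine, CH2Cl2, 0 °C
Reagents that add atoms: tert-butyldimethylsilyl triflate, CC(C)(C)[Si](C)(C)OS(=O)(=O)C(F)(F)F
Why: Bis-silylation masks both hydroxyls for the organolithium step with groups that leave in the final fluoride step.

Step 19
Reactants: 30 aryl bromide; 13 furofuranone
Product: 32 hemiketal (3aS,4R,6aS)-1-aryl-1-hydroxy-4-[3-methoxy-4-(triisopropylsilyloxy)phenyl]tetrahydro-1H,3H-furo[3,4-c]furan (anomer mixture; in equilibrium with the hydroxy ketone), via aryllithium 31 (not isolated)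
Conditions: t-BuLi (2 equiv), THF, −78 °C; then 13, −78 °C; H2O quench at −78 °C
Reagents that add atoms: none
Why: Bromine–lithium exchange and 1,2-addition of the aryllithium to the lactone stop at the lithium hemiketalate at low temperature, forming the C7'–aryl bond.

Step 20
Reactants: 32 hemiketal
Product: 33 tetrasilyl ether of the target (7R,8S,7'S,8'S,7''R,8''R)
Conditions: Et3SiH, BF3·OEt2, CH2Cl2, −78 °C
Reagents that add atoms: none
Why: Ionic hydrogenation: BF3 ionises the hemiketal to the aryl-conjugated bicyclic oxocarbenium ion and Et3SiH delivers hydride to its convex (exo) face, so the aryl group ends endo (7'S); the hemiketal ionises far faster than the other benzylic C–O bonds at −78 °C.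

Step 21
Reactants: 33 tetrasilyl ether
Product: 34 target, (1R,2R)-2-{4-[(1S,3aS,4R,6aS)-4-(4-hydroxy-3-methoxyphenyl)tetrahydro-1H,3H-furo[3,4-c]furan-1-yl]-2,6-dimethoxyphenoxy}-1-(4-hydroxy-3,5-dimethoxyphenyl)propane-1,3-diol
Conditions: TBAF, AcOH, THF, 0 °C to rt
Reagents that add atoms: none
Why: Fluoride-mediated desilylation removes all four silyl groups; the acetic acid buffer avoids base- or acid-induced epimerisation of the benzylic ethers.

**Compound list**
1 | catechol | Oc1ccccc1O | starting material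
2 | 2-methoxyphenol | COc1ccccc1O | intermediate
3 | 4-bromo-2-methoxyphenol | COc1cc(Br)ccc1O | intermediate
4 | (4-bromo-2-methoxyphenoxy)triisopropylsilane | COc1cc(Br)ccc1O[Si](C(C)C)(C(C)C)C(C)C | intermediate
5 | prop-2-yn-1-ol | OCC#C | starting material
6 | 3-[3-methoxy-4-(triisopropylsilyloxy)phenyl]prop-2-yn-1-ol | COc1cc(C#CCO)ccc1O[Si](C(C)C)(C(C)C)C(C)C | intermediate
7 | (Z)-3-[3-methoxy-4-(triisopropylsilyloxy)phenyl]prop-2-en-1-ol | COc1cc(/C=C\CO)ccc1O[Si](C(C)C)(C(C)C)C(C)C | intermediate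
8 | bromoacetyl bromide | BrCC(Br)=O | starting material
9 | (Z)-3-[3-methoxy-4-(triisopropylsilyloxy)phenyl]allyl bromoacetate | COc1cc(/C=C\COC(=O)CBr)ccc1O[Si](C(C)C)(C(C)C)C(C)C | intermediate
10 | (Z)-3-[3-methoxy-4-(triisopropylsilyloxy)phenyl]allyl diazoacetate | COc1cc(/C=C\COC(=O)C=[N+]=[N-])ccc1O[Si](C(C)C)(C(C)C)C(C)C | intermediate
11 | (1R,5S,6R)-6-[3-methoxy-4-(triisopropylsilyloxy)phenyl]-3-oxabicyclo[3.1.0]hexan-2-one | O=C1OC[C@H]2[C@@H](c3ccc(O[Si](C(C)C)(C(C)C)C(C)C)c(OC)c3)[C@@H]12 | intermediate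
12 | 1,3,5-trioxane (formaldehyde trimer) | C1OCOCO1 | starting material
13 | (3aS,4R,6aS)-4-[3-methoxy-4-(triisopropylsilyloxy)phenyl]tetrahydro-1H,3H-furo[3,4-c]furan-1-one | COc1cc([C@@H]2OC[C@@H]3[C@H]2COC3=O)ccc1O[Si](C(C)C)(C(C)C)C(C)C | intermediate
14 | resorcinol | Oc1cccc(O)c1 | starting material
15 | 1,3-dimethoxybenzene | COc1cccc(OC)c1 | intermediate
16 | (2,6-dimethoxyphenyl)lithium | COc1cccc(OC)c1[Li] | intermediate
17 | dimethyl (2,6-dimethoxyphenyl)boronate | COB(OC)c1c(OC)cccc1OC | intermediate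
18 | 2,6-dimethoxyphenol | COc1cccc(OC)c1O | intermediate
19 | 4-bromo-2,6-dimethoxyphenol | COc1cc(Br)cc(OC)c1O | intermediate
20 | bromoacetic acid | OC(=O)CBr | starting material
21 | (4-bromo-2,6-dimethoxyphenoxy)acetic acid | COc1cc(Br)cc(OC)c1OCC(=O)O | intermediate
22 | (4-bromo-2,6-dimethoxyphenoxy)acetic pivalic anhydride | COc1cc(Br)cc(OC)c1OCC(=O)OC(=O)C(C)(C)C | intermediate
23 | (S)-4-benzyl-3-[(4-bromo-2,6-dimethoxyphenoxy)acetyl]oxazolidin-2-one | COc1cc(Br)cc(OC)c1OCC(=O)N1[C@@H](Cc2ccccc2)COC1=O | intermediate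
24 | (4-bromo-2,6-dimethoxyphenoxy)(tert-butyl)dimethylsilane | COc1cc(Br)cc(OC)c1O[Si](C)(C)C(C)(C)C | intermediate
25 | [4-(tert-butyldimethylsilyloxy)-3,5-dimethoxyphenyl]lithium | COc1cc([Li])cc(OC)c1O[Si](C)(C)C(C)(C)C | intermediate
26 | 4-(tert-butyldimethylsilyloxy)-3,5-dimethoxybenzaldehyde | COc1cc(C=O)cc(OC)c1O[Si](C)(C)C(C)(C)C | intermediate
27 | (Z)-dibutylboron enolate of 23 | CCCCB(CCCC)O/C(=C\Oc1c(OC)cc(Br)cc1OC)N1[C@@H](Cc2ccccc2)COC1=O | intermediate
28 | (S)-4-benzyl-3-[(2S,3R)-2-(4-bromo-2,6-dimethoxyphenoxy)-3-[4-(tert-butyldimethylsilyloxy)-3,5-dimethoxyphenyl]-3-hydroxypropanoyl]oxazolidin-2-one | COc1cc(Br)cc(OC)c1O[C@H](C(=O)N1[C@@H](Cc2ccccc2)COC1=O)[C@H](O)c1cc(OC)c(O[Si](C)(C)C(C)(C)C)c(OC)c1 | intermediate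
29 | (1R,2R)-2-(4-bromo-2,6-dimethoxyphenoxy)-1-[4-(tert-butyldimethylsilyloxy)-3,5-dimethoxyphenyl]propane-1,3-diol | COc1cc(Br)cc(OC)c1O[C@H](CO)[C@H](O)c1cc(OC)c(O[Si](C)(C)C(C)(C)C)c(OC)c1 | intermediate
30 | 1,3-bis(tert-butyldimethylsilyl) ether of 29 | COc1cc(Br)cc(OC)c1O[C@H](CO[Si](C)(C)C(C)(C)C)[C@H](O[Si](C)(C)C(C)(C)C)c1cc(OC)c(O[Si](C)(C)C(C)(C)C)c(OC)c1 | intermediate
31 | aryllithium from 30 | COc1cc([Li])cc(OC)c1O[C@H](CO[Si](C)(C)C(C)(C)C)[C@H](O[Si](C)(C)C(C)(C)C)c1cc(OC)c(O[Si](C)(C)C(C)(C)C)c(OC)c1 | intermediate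
32 | aryl hemiketal from 13 and 31 (anomeric centre undefined) | COc1cc([C@@H]2OC[C@@H]3[C@H]2COC3(O)c2cc(OC)c(O[C@H](CO[Si](C)(C)C(C)(C)C)[C@H](O[Si](C)(C)C(C)(C)C)c3cc(OC)c(O[Si](C)(C)C(C)(C)C)c(OC)c3)c(OC)c2)ccc1O[Si](C(C)C)(C(C)C)C(C)C | intermediate
33 | tetrasilyl ether of the target (one TIPS, three TBS) | COc1cc([C@@H]2OC[C@@H]3[C@H]2CO[C@@H]3c2cc(OC)c(O[C@H](CO[Si](C)(C)C(C)(C)C)[C@H](O[Si](C)(C)C(C)(C)C)c3cc(OC)c(O[Si](C)(C)C(C)(C)C)c(OC)c3)c(OC)c2)ccc1O[Si](C(C)C)(C(C)C)C(C)C | intermediate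
34 | (1R,2R)-2-{4-[(1S,3aS,4R,6aS)-4-(4-hydroxy-3-methoxyphenyl)tetrahydro-1H,3H-furo[3,4-c]furan-1-yl]-2,6-dimethoxyphenoxy}-1-(4-hydroxy-3,5-dimethoxyphenyl)propane-1,3-diol | COc1cc([C@@H]2OC[C@@H]3[C@H]2CO[C@@H]3c2cc(OC)c(O[C@H](CO)[C@H](O)c3cc(OC)c(O)c(OC)c3)c(OC)c2)ccc1O | target

**Step count**
Total: 21 steps. Longest linear sequence: 11 steps (1–8, then 19–21; the sequence 9–13, 16–21 is equally long).

**Steps most likely to fail**

Step 8 (proposed new ring expansion; a single lactone acceptor may not activate the cyclopropane enough, or the benzylic cation may eliminate).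

Step 19 (enolisation of the lactone or double addition of the precious aryllithium). The fallback sets out from 13, which is reduced with i-Bu2AlH at −78 °C to the lactol F1. After deprotonation with NaH, F1 takes up aryllithium 31 at the aldehyde tautomer to give the diol F2 as a mixture of carbinol epimers. Selective benzylic oxidation of F2 with MnO2 gives the hydroxy ketone, which is the open tautomer of 32, where the route is rejoined.

Step 20 (loss of endo selectivity, or ionisation and reduction of the other electron-rich benzylic C–O bonds). The fallback sets out from 32. Its hydroxy ketone tautomer is reduced under reagent control with BH3·SMe2 and Me-CBS of the enantiomeric series that gives the (S)-carbinol diol F3. Selective sulfonylation of the primary hydroxyl with TsCl in pyridine gives the mono-tosylate F4. NaH then closes the ring by Williamson displacement at the primary carbon, with retention at C7', and the route is rejoined at 33.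

**Further compounds**
F1 | step 19 | lactol from 13, (3aS,4R,6aS)-4-[3-methoxy-4-(triisopropylsilyloxy)phenyl]tetrahydro-1H,3H-furo[3,4-c]furan-1-ol (anomer mixture) | COc1cc([C@@H]2OC[C@@H]3[C@H]2COC3O)ccc1O[Si](C(C)C)(C(C)C)C(C)C
F2 | step 19 | ring-opened diol from F1 and 31 (carbinol epimers) | COc1cc([C@@H]2OC[C@@H](C(O)c3cc(OC)c(O[C@H](CO[Si](C)(C)C(C)(C)C)[C@H](O[Si](C)(C)C(C)(C)C)c4cc(OC)c(O[Si](C)(C)C(C)(C)C)c(OC)c4)c(OC)c3)[C@H]2CO)ccc1O[Si](C(C)C)(C(C)C)C(C)C
F3 | step 20 | (S)-carbinol diol from reduction of 32 | COc1cc([C@@H]2OC[C@@H]([C@H](O)c3cc(OC)c(O[C@H](CO[Si](C)(C)C(C)(C)C)[C@H](O[Si](C)(C)C(C)(C)C)c4cc(OC)c(O[Si](C)(C)C(C)(C)C)c(OC)c4)c(OC)c3)[C@H]2CO)ccc1O[Si](C(C)C)(C(C)C)C(C)C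
F4 | step 20 | primary mono-tosylate of F3 | COc1cc([C@@H]2OC[C@@H]([C@H](O)c3cc(OC)c(O[C@H](CO[Si](C)(C)C(C)(C)C)[C@H](O[Si](C)(C)C(C)(C)C)c4cc(OC)c(O[Si](C)(C)C(C)(C)C)c(OC)c4)c(OC)c3)[C@H]2COS(=O)(=O)c5ccc(C)cc5)ccc1O[Si](C(C)C)(C(C)C)C(C)C
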